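**Strategy.** Hansforester J holds one motif twice. On ring A and on ring C, a benzylic CH2 is bonded to an (R)-CH(CH3)–O carbon whose oxygen carries an (R)-3-oxybutanoyl group. That carbon has the oxidation level of the acetaldehyde carbonyl carbon, so the route cuts the ArCH2–CH(O) bond. In one operation a chiral nickel catalyst joins 3,5-bis(benzyloxy)benzylzinc bromide to the 1-bromoethyl ester (both epimers) of (R)-3-(tert-butyldiphenylsilyloxy)butanoic acid. This forms the C–C bond and sets the carbinol stereocentre with the ester already in place. Both halves come from this product: one portion is desilylated, and the other is carboxylated ortho to its side chain to give ring C. One esterification and two deprotections follow.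

Key step: step 5

Remark: all four stereocentres of the target are (R). Two come unchanged from methyl (R)-3-hydroxybutanoate and two from step 5, because compound 9 is used twice.

Assumption: the sense of induction with a benzylic zinc reagent cannot be derived safely from the alkylzinc cases, so "BOX ligand" means whichever commercial antipode of 2,2'-(propane-2,2-diyl)bis(cis-4,5-diphenyl-4,5-dihydrooxazole) gives the (R)-carbinol ester, to be fixed in a trial run against an authentic sample of 9.

**Step 1**
Reactants: 1 methyl (R)-3-hydroxybutanoate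
Product: 2 methyl (R)-3-(tert-butyldiphenylsilyloxy)butanoate
Conditions: TBDPSCl, imidazole, DMF, 0 °C to rt
Reagents that add atoms: tert-butyldiphenylsilyl chloride, CC(C)(C)[Si](Cl)(c1ccccc1)c1ccccc1
Why: Imidazole-promoted silylation of a secondary alcohol leaves the stereocentre untouched, and this bulky, acid-tolerant silyl ether is chosen because it must later survive HBr, ZnBr2 and POCl3/DMF.

**Step 2**
Reactants: 2 methyl (R)-3-(tert-butyldiphenylsilyloxy)butanoate
Product: 3 (R)-3-(tert-butyldiphenylsilyloxy)butanoic acid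
Conditions: LiOH·H2O, THF/MeOH/H2O, 0 °C to rt; then 1 M HCl to pH 3
Reagents that add atoms: lithium hydroxide, [Li+].[OH-]
Why: Saponification of a methyl ester at or below room temperature is mild enough to avoid E1cB loss of the silyloxy group and does not touch C3.

**Step 3**
Reactants: 3 (R)-3-(tert-butyldiphenylsilyloxy)butanoic acid; 4 acetaldehyde
Product: 6 1-bromoethyl (R)-3-(tert-butyldiphenylsilyloxy)butanoate (both epimers at the bromo carbon), via acyl bromide 5 (not isolated)
Conditions: (COBr)2, DMF (cat.), CH2Cl2, 0 °C to rt, evaporate; then MeCHO, ZnBr2 (2 mol %), CH2Cl2, −20 to 0 °C; volatiles removed, used crude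
Reagents that add atoms: oxalyl bromide, O=C(Br)C(=O)Br
Why: Acyl bromide formation gives only volatile by-products, and the Lewis-acid-catalysed addition of an acyl bromide across an aldehyde C=O is the classical route to 1-bromoalkyl esters, while the unselective new C–Br centre does not matter because step 5 erases it.

**Step 4**
Reactants: 7 3,5-bis(benzyloxy)benzyl bromide
Product: 8 3,5-bis(benzyloxy)benzylzinc bromide (titrated THF solution)
Conditions: Zn dust (activated with BrCH2CH2Br and TMSCl, a few mol %), THF, 0 °C, slow addition of 7; decant, titrate with I2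
Reagents that add atoms: zinc, [Zn]
Why: Oxidative insertion of activated zinc into a benzylic C–Br bond is a standard way to benzylic zinc halides, and low temperature with slow addition should keep Wurtz coupling down while the aryl benzyl ethers stay inert.

**Step 5**
Reactants: 6 1-bromoethyl (R)-3-(tert-butyldiphenylsilyloxy)butanoate (both epimers); 8 3,5-bis(benzyloxy)benzylzinc bromide
Product: 9 (R)-1-[3,5-bis(benzyloxy)phenyl]propan-2-yl (R)-3-(tert-butyldiphenylsilyloxy)butanoate
Conditions: NiBr2·glyme (10 mol %), BOX ligand (12 mol %), THF/DMA, −20 °C, 8 (1.3 equiv) added by syringe pump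
Reagents that add atoms: none
Why: Proposed new method: a monovalent nickel–BOX species should abstract bromine from either epimer of 6 to give one planar α-acyloxyethyl radical, a divalent benzylnickel complex formed by transmetalation from 8 should capture it, and reductive elimination from trivalent nickel should form the ArCH2–CH(O) bond and return monovalent nickel. The closest known reaction type is the nickel/bis(oxazoline)-catalysed enantioconvergent Negishi coupling of racemic 1-bromoalkyl esters with unactivated alkylzinc halides, and only the benzylic nucleophile is new. No ring is closed. The single new stereocentre, the carbinol carbon, should be set as (R) by the ligand, because both epimers lose their configuration in the radical and the ester carbonyl oxygen can bind to nickel and so help the catalyst to tell the acyloxy group from CH3. The step needs catalyst control over the resident C3 stereocentre, which lies four bonds from the radical carbon and should bias little, and it needs cross-coupling to outrun bibenzyl formation and the uncatalysed ZnBr2-promoted substitution, which slow addition of 8, low temperature and the donor cosolvent should secure. As the acyl group is a single enantiomer, any leakage would appear as a diastereomer that chromatography can remove.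

**Step 6** (first portion of 9)
Reactants: 9 (R)-1-[3,5-bis(benzyloxy)phenyl]propan-2-yl (R)-3-(tert-butyldiphenylsilyloxy)butanoate
Product: 10 (R)-1-[3,5-bis(benzyloxy)phenyl]propan-2-yl (R)-3-hydroxybutanoate
Conditions: HF·pyridine, THF/pyridine, 0 °C to rt
Reagents that add atoms: none
Why: Fluoride-driven Si–O cleavage in a weakly acidic medium frees the alcohol without the E1cB elimination that a basic fluoride source could start in a β-oxy ester, and no C–O bond at a stereocentre is broken.

**Step 7** (second portion of 9)
Reactants: 9 (R)-1-[3,5-bis(benzyloxy)phenyl]propan-2-yl (R)-3-(tert-butyldiphenylsilyloxy)butanoate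
Product: 12 (R)-1-[3,5-bis(benzyloxy)-2-formylphenyl]propan-2-yl (R)-3-(tert-butyldiphenylsilyloxy)butanoate, via aryl iminium salt 11 (not isolated)
Conditions: POCl3, DMF, 0 to 50 °C; then aq NaOAc, rt
Reagents that add atoms: N,N-dimethylformamide, CN(C)C=O; water, O
Why: Vilsmeier–Haack formylation of a 3,5-dialkoxy-alkylbenzene goes to C2 (equivalent to C6), para to one benzyloxy group and ortho to the other, rather than to the crowded C4 between both, and the ester and the diphenylsilyl ether tolerate the reagent.

**Step 8**
Reactants: 12 (R)-1-[3,5-bis(benzyloxy)-2-formylphenyl]propan-2-yl (R)-3-(tert-butyldiphenylsilyloxy)butanoate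
Product: 13 2,4-bis(benzyloxy)-6-{(R)-2-[(R)-3-(tert-butyldiphenylsilyloxy)butanoyloxy]propyl}benzoic acid
Conditions: NaClO2, NaH2PO4, 2-methyl-2-butene, t-BuOH/THF/H2O, 0 °C to rt
Reagents that add atoms: sodium chlorite, [Na+].[O-]Cl=O
Why: Pinnick oxidation turns the hindered aryl aldehyde into the acid under buffered conditions, and the alkene scavenger traps HOCl so that the electron-rich ring should not be chlorinated.

**Step 9**
Reactants: 13 2,4-bis(benzyloxy)-6-{(R)-2-[(R)-3-(tert-butyldiphenylsilyloxy)butanoyloxy]propyl}benzoic acid; 10 (R)-1-[3,5-bis(benzyloxy)phenyl]propan-2-yl (R)-3-hydroxybutanoate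
Product: 15 (R)-4-{[(R)-1-(3,5-bis(benzyloxy)phenyl)propan-2-yl]oxy}-4-oxobutan-2-yl 2,4-bis(benzyloxy)-6-{(R)-2-[(R)-3-(tert-butyldiphenylsilyloxy)butanoyloxy]propyl}benzoate, via acid chloride 14 (not isolated)
Conditions: (COCl)2, DMF (cat.), CH2Cl2, 0 °C to rt, evaporate; then 10, pyridine, DMAP (20 mol %), CH2Cl2, 0 °C to rt
Reagents that add atoms: none
Why: DMAP-catalysed acylation of a secondary alcohol by an aroyl chloride uses the smallest activated form of the di-ortho-substituted acid, keeps the carbinol C–O bond and hence its (R) configuration, and relies on a base too weak to eliminate the β-acyloxy ester.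

**Step 10**
Reactants: 15 fully protected tetraester
Product: 16 (R)-4-{[(R)-1-(3,5-bis(benzyloxy)phenyl)propan-2-yl]oxy}-4-oxobutan-2-yl 2,4-bis(benzyloxy)-6-{(R)-2-[(R)-3-hydroxybutanoyloxy]propyl}benzoate
Conditions: HF·pyridine, THF/pyridine, 0 °C to rt
Reagents that add atoms: none
Why: The same non-basic fluoride desilylation as in step 6 removes the last silyl ether while the three ester links, two of them β-acyloxy esters prone to elimination by base, stay intact.

**Step 11**
Reactants: 16 tetrabenzyl ether of the target
Product: 17 Hansforester J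
Conditions: H2 (1 atm), 10% Pd/C, EtOAc/EtOH, rt
Reagents that add atoms: none
Why: Catalytic hydrogenolysis cleaves the four aryl benzyl ethers, whereas the carbinol esters are homobenzylic and not benzylic, so no C–O bond at a stereocentre is at risk.

**Compound list**
1 | methyl (R)-3-hydroxybutanoate | C[C@@H](O)CC(=O)OC | starting material
2 | methyl (R)-3-(tert-butyldiphenylsilyloxy)butanoate | COC(=O)C[C@@H](C)O[Si](c1ccccc1)(c1ccccc1)C(C)(C)C | intermediate
3 | (R)-3-(tert-butyldiphenylsilyloxy)butanoic acid | OC(=O)C[C@@H](C)O[Si](c1ccccc1)(c1ccccc1)C(C)(C)C | intermediate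
4 | acetaldehyde | CC=O | starting material
5 | (R)-3-(tert-butyldiphenylsilyloxy)butanoyl bromide | BrC(=O)C[C@@H](C)O[Si](c1ccccc1)(c1ccccc1)C(C)(C)C | intermediate
6 | 1-bromoethyl (R)-3-(tert-butyldiphenylsilyloxy)butanoate, both epimers at the bromo carbon | CC(Br)OC(=O)C[C@@H](C)O[Si](c1ccccc1)(c1ccccc1)C(C)(C)C | intermediate
7 | 3,5-bis(benzyloxy)benzyl bromide | BrCc1cc(OCc2ccccc2)cc(OCc2ccccc2)c1 | starting material
8 | 3,5-bis(benzyloxy)benzylzinc bromide | Br[Zn]Cc1cc(OCc2ccccc2)cc(OCc2ccccc2)c1 | intermediate
9 | (R)-1-[3,5-bis(benzyloxy)phenyl]propan-2-yl (R)-3-(tert-butyldiphenylsilyloxy)butanoate | C[C@H](Cc1cc(OCc2ccccc2)cc(OCc2ccccc2)c1)OC(=O)C[C@@H](C)O[Si](c1ccccc1)(c1ccccc1)C(C)(C)C | intermediate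
10 | (R)-1-[3,5-bis(benzyloxy)phenyl]propan-2-yl (R)-3-hydroxybutanoate | C[C@H](Cc1cc(OCc2ccccc2)cc(OCc2ccccc2)c1)OC(=O)C[C@@H](C)O | intermediate
11 | N-{2,4-bis(benzyloxy)-6-[(R)-2-((R)-3-(tert-butyldiphenylsilyloxy)butanoyloxy)propyl]benzylidene}-N-methylmethanaminium dichlorophosphate | C[C@H](Cc1cc(OCc2ccccc2)cc(OCc2ccccc2)c1C=[N+](C)C)OC(=O)C[C@@H](C)O[Si](c1ccccc1)(c1ccccc1)C(C)(C)C.[O-]P(=O)(Cl)Cl | intermediate
12 | (R)-1-[3,5-bis(benzyloxy)-2-formylphenyl]propan-2-yl (R)-3-(tert-butyldiphenylsilyloxy)butanoate | C[C@H](Cc1cc(OCc2ccccc2)cc(OCc2ccccc2)c1C=O)OC(=O)C[C@@H](C)O[Si](c1ccccc1)(c1ccccc1)C(C)(C)C | intermediate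
13 | 2,4-bis(benzyloxy)-6-{(R)-2-[(R)-3-(tert-butyldiphenylsilyloxy)butanoyloxy]propyl}benzoic acid | C[C@H](Cc1cc(OCc2ccccc2)cc(OCc2ccccc2)c1C(=O)O)OC(=O)C[C@@H](C)O[Si](c1ccccc1)(c1ccccc1)C(C)(C)C | intermediate
14 | 2,4-bis(benzyloxy)-6-{(R)-2-[(R)-3-(tert-butyldiphenylsilyloxy)butanoyloxy]propyl}benzoyl chloride | C[C@H](Cc1cc(OCc2ccccc2)cc(OCc2ccccc2)c1C(=O)Cl)OC(=O)C[C@@H](C)O[Si](c1ccccc1)(c1ccccc1)C(C)(C)C | intermediate
15 | (R)-4-{[(R)-1-(3,5-bis(benzyloxy)phenyl)propan-2-yl]oxy}-4-oxobutan-2-yl 2,4-bis(benzyloxy)-6-{(R)-2-[(R)-3-(tert-butyldiphenylsilyloxy)butanoyloxy]propyl}benzoate | C[C@H](Cc1cc(OCc2ccccc2)cc(OCc2ccccc2)c1)OC(=O)C[C@@H](C)OC(=O)c1c(OCc2ccccc2)cc(OCc2ccccc2)cc1C[C@@H](C)OC(=O)C[C@@H](C)O[Si](c1ccccc1)(c1ccccc1)C(C)(C)C | intermediate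
16 | (R)-4-{[(R)-1-(3,5-bis(benzyloxy)phenyl)propan-2-yl]oxy}-4-oxobutan-2-yl 2,4-bis(benzyloxy)-6-{(R)-2-[(R)-3-hydroxybutanoyloxy]propyl}benzoate | C[C@H](Cc1cc(OCc2ccccc2)cc(OCc2ccccc2)c1)OC(=O)C[C@@H](C)OC(=O)c1c(OCc2ccccc2)cc(OCc2ccccc2)cc1C[C@@H](C)OC(=O)C[C@@H](C)O | intermediate
17 | Hansforester J, (R)-4-{[(R)-1-(3,5-dihydroxyphenyl)propan-2-yl]oxy}-4-oxobutan-2-yl 2,4-dihydroxy-6-{(R)-2-[(R)-3-hydroxybutanoyloxy]propyl}benzoate | C[C@H](Cc1cc(O)cc(O)c1)OC(=O)C[C@@H](C)OC(=O)c1c(O)cc(O)cc1C[C@@H](C)OC(=O)C[C@@H](C)O | target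

**Total step count:** 11
**Longest linear sequence:** 9 steps (1, 2, 3, 5, 7, 8, 9, 10, 11)

**Steps most likely to fail**

1. **Step 5.**
   - *What may go wrong:* the flat, fast-transmetalating benzyl group may give weak facial discrimination at nickel. The benzyl fragment may homocouple. Uncatalysed Lewis-acid substitution at the bromo carbon may erode the stereochemical outcome.
   - *Fallback (known chemistry):* the stereocentre is taken from the chiral pool and the ester is made afterwards. Commercial 1-bromo-3,5-bis(benzyloxy)benzene is converted with Mg in THF into [3,5-bis(benzyloxy)phenyl]magnesium bromide F1. F1 opens (R)-propylene oxide at its CH2 terminus under CuI catalysis (THF, −30 to 0 °C) to give (R)-1-[3,5-bis(benzyloxy)phenyl]propan-2-ol F2, with the epoxide stereocentre untouched. Steglich esterification of F2 with acid 3 (EDC, DMAP, CH2Cl2) then gives 9.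
   - *Route connection:* the fallback sets out from 3 and comes back at 9. Material made this way also serves as the reference sample for assigning the outcome of step 5.

2. **Step 9.**
   - *What may go wrong:* acyl transfer at the di-ortho-substituted carbonyl may be slow, which leaves time for base-induced elimination of the β-oxy ester or for decay of the activated acid.
   - *Fallback:* the roles are reversed so that the carbinol carbon becomes the electrophile, which is insensitive to crowding at the carbonyl. Because this inverts the carbinol, alcohol 10 is first epimerised by a redox pair. Dess–Martin periodinane (CH2Cl2, rt) gives (R)-1-[3,5-bis(benzyloxy)phenyl]propan-2-yl 3-oxobutanoate F3. Noyori asymmetric hydrogenation (H2, RuCl2[(S)-BINAP], EtOH/CH2Cl2, 40 °C) gives (R)-1-[3,5-bis(benzyloxy)phenyl]propan-2-yl (S)-3-hydroxybutanoate F4. The Mitsunobu reaction of F4 with acid 13 (PPh3, DIAD, toluene, 0 °C to rt) gives 15 with inversion to (R).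
   - *Route connection:* the fallback sets out from 10 and comes back at 15.

3. **Step 3.**
   - *What may go wrong:* the silyloxy group may be lost from the acyl bromide under acid. Acetaldehyde may oligomerise on ZnBr2. The bromo ester may hydrolyse on handling.
   - *Fallback:* the acyl bromide is avoided altogether. Acid 3 undergoes transvinylation with vinyl acetate (Pd(OAc)2, KOH (cat.), neat vinyl acetate, rt to 40 °C) to give vinyl (R)-3-(tert-butyldiphenylsilyloxy)butanoate F5, which can be purified. Markovnikov hydrobromination with one equivalent of anhydrous HBr in CH2Cl2 at −40 °C gives 6, ready for use after evaporation.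
   - *Route connection:* the fallback sets out from 3 and comes back at 6.

**Further compounds**
F1 | step 5 | [3,5-bis(benzyloxy)phenyl]magnesium bromide | Br[Mg]c1cc(OCc2ccccc2)cc(OCc2ccccc2)c1
F2 | step 5 | (R)-1-[3,5-bis(benzyloxy)phenyl]propan-2-ol | C[C@@H](O)Cc1cc(OCc2ccccc2)cc(OCc2ccccc2)c1
F3 | step 9 | (R)-1-[3,5-bis(benzyloxy)phenyl]propan-2-yl 3-oxobutanoate | C[C@H](Cc1cc(OCc2ccccc2)cc(OCc2ccccc2)c1)OC(=O)CC(C)=O
F4 | step 9 | (R)-1-[3,5-bis(benzyloxy)phenyl]propan-2-yl (S)-3-hydroxybutanoate | C[C@H](Cc1cc(OCc2ccccc2)cc(OCc2ccccc2)c1)OC(=O)C[C@H](C)O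
F5 | step 3 | vinyl (R)-3-(tert-butyldiphenylsilyloxy)butanoate | C=COC(=O)C[C@@H](C)O[Si](c1ccccc1)(c1ccccc1)C(C)(C)C
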